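**Strategy.** Ring A (ent-kaurane numbering throughout) contains a Claisen retron: C6, the hydroxymethyl carbon on C5, lies two bonds from the C2=C3 olefin through the gem-dimethyl carbon C4. Raising C6 to the acid level and tying its oxygen to C2 gives a δ-lactone, (R)-4-methylidene-6-(2-methylpropenyl)oxan-2-one, that contains no carbocycle. Its silyl ketene acetal undergoes a ring-contracting Ireland–Claisen rearrangement that forms the C4–C5 bond, closes ring A, creates the quaternary C4, places the C2=C3 olefin and transfers chirality from C2 to C5. C5 then steers the spiro centre C10, which steers the cycloaddition that sets C8 and C9, and from there C13 and C16.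

Key step: step 5

Remark on numbering: C1 ring A ketone, C2=C3, C4 gem-dimethyl carbon, C5, C6 hydroxymethyl, C7 lactone carbonyl, C8, C9, C10 spiro carbon, C11–C14 ring C, C15 ketone, C16 carbinol carbon, C20 lactone methylene.

Remark on labile centres: the epoxide centre in 14/15, C8 in 22/23 and C16 in 27/28 are each made planar again in a later step; 14, 15, 19 and 28 are drawn as the epimer expected to predominate, and 22, 23 and 27 are written without a descriptor at the labile centre.

Step 1
Reactants: 1 3-methylbut-3-en-1-ol
Product: 2 tert-butyldimethyl[(3-methylbut-3-en-1-yl)oxy]silane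
Conditions: t-BuMe2SiCl, imidazole, CH2Cl2, 0 °C to rt
Reagents that add atoms: tert-butyldimethylsilyl chloride, CC(C)(C)[Si](C)(C)Cl
Why: Imidazole-promoted silylation masks the hydroxyl so that the allylic methyl group can be metalated in step 2; no stereocentre is formed.

Step 2
Reactants: 2 tert-butyldimethyl[(3-methylbut-3-en-1-yl)oxy]silane; 3 3-methylbut-2-enal
Product: 6 (5R)-1-[(tert-butyldimethylsilyl)oxy]-7-methyl-3-methylideneoct-6-en-5-ol, via allylpotassium 4 (not isolated), via allylborane 5 (not isolated)
Conditions: n-BuLi, KOt-Bu, THF, −78 to −50 °C; (+)-Ipc2BOMe, −78 °C; BF3·OEt2; then 3, −78 °C; NaOH, H2O2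
Reagents that add atoms: none
Why: Brown asymmetric allylboration: the n-BuLi/KOt-Bu superbase metalates the methallyl methyl group, exchange to boron and methoxide abstraction by BF3 give 5, which adds to 3 through a chair-like six-membered transition state in which the isopinocampheyl groups (from (−)-α-pinene) expose the re face of the aldehyde, setting the (R)-carbinol centre C2.

Step 3
Reactants: 6 (5R)-1-[(tert-butyldimethylsilyl)oxy]-7-methyl-3-methylideneoct-6-en-5-ol
Product: 7 (5R)-7-methyl-3-methylideneoct-6-ene-1,5-diol
Conditions: Bu4NF, THF, 0 °C to rt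
Reagents that add atoms: none
Why: Fluoride-induced desilylation frees the primary hydroxyl without touching the allylic alcohol or the alkenes; no stereocentre changes.

Step 4
Reactants: 7 (5R)-7-methyl-3-methylideneoct-6-ene-1,5-diol
Product: 9 (6R)-4-methylidene-6-(2-methylprop-1-en-1-yl)oxan-2-one, via hydroxy aldehyde 8 (not isolated)
Conditions: 2,2,6,6-tetramethylpiperidin-1-oxyl (cat.), PhI(OAc)2, CH2Cl2, rt
Reagents that add atoms: none
Why: Oxoammonium-mediated oxidative lactonisation of a 1,5-diol: the primary alcohol is oxidised first, aldehyde 8 closes to the lactol with the C2 hydroxyl and a second oxidation gives the δ-lactone under near-neutral conditions that should keep the exocyclic alkene out of conjugation; C2 is untouched.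

Step 5
Reactants: 9 (6R)-4-methylidene-6-(2-methylprop-1-en-1-yl)oxan-2-one
Product: 12 (1S)-2,2-dimethyl-6-methylidenecyclohex-3-ene-1-carboxylic acid, via silyl ketene acetal 10 (not isolated), via silyl ester 11 (not isolated)
Conditions: LiN(i-Pr)2, Me3SiCl, Et3N, THF, −78 °C; then toluene, 110 °C; then 1 M HCl, THF
Reagents that add atoms: none
Why: The only enolisable position of 9 is C5 (α to the lactone carbonyl and allylic), so LiN(i-Pr)2 with Me3SiCl present gives the cyclic silyl ketene acetal 10, an allyl vinyl ether locked in the ring, which on heating undergoes a suprafacial [3,3]-sigmatropic shift that forms C4–C5 while the O–C2 bond breaks (Ireland–Claisen rearrangement in its ring-contracting mode). The closest known reaction type is the Claisen ring contraction of alkenyl-substituted lactone silyl ketene acetals to cycloalkene carboxylic acids. Ring A is closed by this sigmatropic ring contraction of the six-membered lactone to the six-membered carbocycle, and because C5 and C2 stay joined through C10–C1 the array must pass through a boat-like transition state of bicyclo[2.2.2] shape. The new stereocentre C5 is controlled by C2: the 2-methylpropenyl group can only reach the face of the ketene acetal on which it stands, so the (R) centre at C2 is transferred to (S)-C5 while C2 becomes olefinic, and the quaternary carbon C4 carries two identical methyl groups. The step needs bond formation at the fully substituted alkene terminus ahead of ring opening or migration of the exocyclic alkene into conjugation; the in-situ silyl trap, the neutral thermal conditions and the flat neighbours C6 and C10, which keep both C4 methyl groups clear in the boat, are expected to secure this.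

Step 6
Reactants: 12 (1S)-2,2-dimethyl-6-methylidenecyclohex-3-ene-1-carboxylic acid
Product: 13 [(1S)-2,2-dimethyl-6-methylidenecyclohex-3-en-1-yl]methanol
Conditions: LiAlH4, Et2O, 0 °C to rt
Reagents that add atoms: none
Why: Hydride reduction of the carboxylic acid to the primary alcohol; the carboxylate formed first protects C5 from epimerisation and the isolated alkenes are inert.

Step 7
Reactants: 13 [(1S)-2,2-dimethyl-6-methylidenecyclohex-3-en-1-yl]methanol
Product: 14 (5,5-dimethyl-1-oxaspiro[2.5]oct-6-en-4-yl)methanol (epoxide oxygen cis to the hydroxymethyl group)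
Conditions: VO(acac)2 (cat.), t-BuOOH, CH2Cl2, 0 °C to rt
Reagents that add atoms: tert-butyl hydroperoxide, CC(C)(C)OO
Why: Hydroxyl-directed vanadium-catalysed epoxidation: the homoallylic C6 hydroxyl delivers oxygen to the exocyclic C10=C20 alkene on its own face (new spiro centre, oxygen cis to C6), while the more remote C2=C3 alkene next to quaternary C4 should be left; the epoxide configuration is lost in step 9.

Step 8
Reactants: 14 (5,5-dimethyl-1-oxaspiro[2.5]oct-6-en-4-yl)methanol (epoxide oxygen cis to the hydroxymethyl group)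
Product: 15 tert-butyldimethylsilyl ether of 14
Conditions: t-BuMe2SiCl, imidazole, DMF, rt
Reagents that add atoms: tert-butyldimethylsilyl chloride, CC(C)(C)[Si](C)(C)Cl
Why: Silylation of the primary alcohol protects C6–OH for the radical, enolate and Lewis acid steps that follow; no stereocentre changes.

Step 9
Reactants: 15 tert-butyldimethylsilyl ether of 14; 16 2,2,2-trifluoroethyl prop-2-enoate
Product: 18 7-[(tert-butyldimethylsilyloxy)methyl]-8,8-dimethyl-2-oxaspiro[5.5]undec-9-en-3-one (C9 trans to C6), via hydroxy ester 17 (not isolated)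
Conditions: Cp2TiCl2, Zn, 2,4,6-collidine hydrochloride, THF, rt
Reagents that add atoms: none
Why: Nugent–RajanBabu epoxide opening combined with Giese addition: Cp2TiCl (trivalent titanium, made in the flask) opens the epoxide to the tertiary C10 radical, which adds to 16 on the face opposite the C5 silyloxymethyl group, the α-ester radical is reduced and protonated to 17 and the C20 titanium alkoxide closes the δ-lactone, so C10 is set with C9 trans to C6.

Step 10
Reactants: 18 7-[(tert-butyldimethylsilyloxy)methyl]-8,8-dimethyl-2-oxaspiro[5.5]undec-9-en-3-one (C9 trans to C6)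
Product: 20 7-[(tert-butyldimethylsilyloxy)methyl]-8,8-dimethyl-2-oxaspiro[5.5]undec-9-ene-3,11-dione, via allylic alcohol 19 (not isolated)
Conditions: SeO2, 1,4-dioxane, 90 °C
Reagents that add atoms: selenium dioxide, O=[Se]=O
Why: Riley allylic oxidation: the ene reaction of SeO2 at C3 removes a hydrogen from C1, the only allylic C–H carbon because C4 is quaternary, the [2,3]-sigmatropic shift returns oxygen to C1 (alcohol 19, drawn with the hydroxyl on the less hindered face) and further oxidation in the same flask gives the enone, so the position of the ketone is fixed by the mechanism.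

Step 11
Reactants: 20 7-[(tert-butyldimethylsilyloxy)methyl]-8,8-dimethyl-2-oxaspiro[5.5]undec-9-ene-3,11-dione; 21 N-methoxy-N-methylpropanamide
Product: 22 4-propanoyl derivative of 20 (keto form drawn)
Conditions: LiN(SiMe3)2, THF, −78 °C; then 21, −78 to 0 °C; aq NH4Cl
Reagents that add atoms: none
Why: Claisen-type C-acylation of a lactone lithium enolate by a Weinreb amide: C8 is the only enolisable carbon of 20 (the enone has neither α- nor γ-hydrogen) and the chelated tetrahedral adduct prevents over-addition; the new C8 centre is labile and is removed in step 12.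

Step 12
Reactants: 22 4-propanoyl derivative of 20 (keto form drawn)
Product: 24 7-[(tert-butyldimethylsilyloxy)methyl]-8,8-dimethyl-4-propanoyl-2-oxaspiro[5.5]undeca-4,9-diene-3,11-dione, via selenide 23 (not isolated)
Conditions: PhSeCl, pyridine, CH2Cl2, 0 °C; then 30% H2O2, 0 °C
Reagents that add atoms: none
Why: α-Selenenylation of the β-keto lactone at C8 followed by selenoxide syn-elimination toward C9, the only carbon with β-hydrogens, gives the doubly activated C8=C9 alkene; no stereocentre remains at C8.

Step 13
Reactants: 24 7-[(tert-butyldimethylsilyloxy)methyl]-8,8-dimethyl-4-propanoyl-2-oxaspiro[5.5]undeca-4,9-diene-3,11-dione; 25 buta-1,3-diene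
Product: 26 Diels–Alder adduct (ring C cyclohexene with C12=C13 cis-fused to the lactone at C8–C9; C8 propanoyl; C11 syn to C1)
Conditions: ZnCl2, Et2O, sealed tube, 0 °C to rt
Reagents that add atoms: none
Why: Lewis acid-promoted Diels–Alder reaction of an alkylidene β-keto lactone: suprafacial addition makes C8–C14 and C9–C11 cis, so the propanoyl group and H9 share the other face, and the diene should approach C8=C9 past the flat C1 carbonyl, not past C5 with its silyloxymethyl group and the neighbouring gem-dimethyl carbon, which places C11 syn to C1 as in the target.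

Step 14
Reactants: 26 Diels–Alder adduct (ring C cyclohexene with C12=C13 cis-fused to the lactone at C8–C9; C8 propanoyl; C11 syn to C1)
Product: 27 2-bromopropanoyl analogue of 26 (C16 epimers)
Conditions: KN(SiMe3)2, THF, −78 °C; then N-bromosuccinimide, −78 °C
Reagents that add atoms: N-bromosuccinimide, O=C1CCC(=O)N1Br
Why: Enolate bromination: C16 is the only enolisable carbon of 26 (C8 is quaternary, the enone and the lactone carry no α-hydrogen), and both C16 epimers serve in step 15.

Step 15
Reactants: 27 2-bromopropanoyl analogue of 26 (C16 epimers)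
Product: 28 6-O-silyl 16-deoxy precursor (bicyclo[3.2.1]octan-15-one with 16-methyl exo)
Conditions: Bu3SnH (slow addition), azobisisobutyronitrile (cat.), toluene, 80 °C
Reagents that add atoms: none
Why: Tin hydride-mediated 5-exo-trig radical cyclisation: the α-keto radical at C16, held over ring C by the axial acyl group on C8, adds to C13 of the C12=C13 alkene (five-membered closure through C14, expected to beat six-membered closure at C12) and the C12 radical is reduced, so the bicyclo[3.2.1]octane forms with C13 fixed by the bridge; C16 is re-set in step 16.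

Step 16
Reactants: 28 6-O-silyl 16-deoxy precursor (bicyclo[3.2.1]octan-15-one with 16-methyl exo)
Product: 29 6-O-tert-butyldimethylsilyl ether of 30
Conditions: KN(SiMe3)2, THF, −78 °C; then 2-(benzenesulfonyl)-3-phenyloxaziridine; aq NH4Cl
Reagents that add atoms: 2-(benzenesulfonyl)-3-phenyloxaziridine (Davis oxaziridine), O=S(=O)(N1OC1c1ccccc1)c1ccccc1
Why: Davis α-hydroxylation of a ketone enolate: C16 is the only enolisable carbon and the oxaziridine should attack the planar enolate on the exo face of the two-carbon bridge (the side of C14, away from the axial C11 hydrogen), giving the tertiary alcohol with hydroxyl exo and methyl endo.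

Step 17
Reactants: 29 6-O-tert-butyldimethylsilyl ether of 30
Product: 30 target CNP0530135.1 (6,16-dihydroxy-1,15-dioxo-6,7-seco-ent-kaur-2-en-7,20-olide)
Conditions: HF·pyridine, THF, 0 °C to rt
Reagents that add atoms: none
Why: Acidic fluoride desilylation of the primary silyl ether; the non-basic medium avoids α-ketol rearrangement at C15/C16 and leaves all stereocentres untouched.

**Compound list**

1 | 3-methylbut-3-en-1-ol | CC(=C)CCO | starting material
2 | tert-butyldimethyl[(3-methylbut-3-en-1-yl)oxy]silane | CC(=C)CCO[Si](C)(C)C(C)(C)C | intermediate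
3 | 3-methylbut-2-enal | CC(C)=CC=O | starting material
4 | allylpotassium: {2-[2-(tert-butyldimethylsilyloxy)ethyl]prop-2-en-1-yl}potassium (not isolated) | [K+].[CH2-]C(=C)CCO[Si](C)(C)C(C)(C)C | intermediate
5 | allylborane: B-{2-[2-(tert-butyldimethylsilyloxy)ethyl]prop-2-en-1-yl}diisopinocampheylborane from (+)-Ipc2BOMe (not isolated) | C=C(CCO[Si](C)(C)C(C)(C)C)CB([C@H]1C[C@H]2C[C@@H]([C@@H]1C)C2(C)C)[C@H]1C[C@H]2C[C@@H]([C@@H]1C)C2(C)C | intermediate
6 | (5R)-1-[(tert-butyldimethylsilyl)oxy]-7-methyl-3-methylideneoct-6-en-5-ol | CC(C)=C[C@H](O)CC(=C)CCO[Si](C)(C)C(C)(C)C | intermediate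
7 | (5R)-7-methyl-3-methylideneoct-6-ene-1,5-diol | CC(C)=C[C@H](O)CC(=C)CCO | intermediate
8 | hydroxy aldehyde: (5R)-5-hydroxy-7-methyl-3-methylideneoct-6-enal (not isolated) | CC(C)=C[C@H](O)CC(=C)CC=O | intermediate
9 | (6R)-4-methylidene-6-(2-methylprop-1-en-1-yl)oxan-2-one | CC(C)=C[C@H]1CC(=C)CC(=O)O1 | intermediate
10 | silyl ketene acetal: (2R)-4-methylidene-2-(2-methylprop-1-en-1-yl)-6-(trimethylsilyloxy)-3,4-dihydro-2H-pyran (not isolated) | CC(C)=C[C@H]1CC(=C)C=C(O[Si](C)(C)C)O1 | intermediate
11 | silyl ester: trimethylsilyl (1S)-2,2-dimethyl-6-methylidenecyclohex-3-ene-1-carboxylate (not isolated) | C[Si](C)(C)OC(=O)[C@H]1C(=C)CC=CC1(C)C | intermediate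
12 | (1S)-2,2-dimethyl-6-methylidenecyclohex-3-ene-1-carboxylic acid | OC(=O)[C@H]1C(=C)CC=CC1(C)C | intermediate
13 | [(1S)-2,2-dimethyl-6-methylidenecyclohex-3-en-1-yl]methanol | OC[C@H]1C(=C)CC=CC1(C)C | intermediate
14 | (5,5-dimethyl-1-oxaspiro[2.5]oct-6-en-4-yl)methanol (epoxide oxygen cis to the hydroxymethyl group) | OC[C@H]1[C@]2(CO2)CC=CC1(C)C | intermediate
15 | tert-butyldimethylsilyl ether of 14 | CC(C)(C)[Si](C)(C)OC[C@H]1[C@]2(CO2)CC=CC1(C)C | intermediate
16 | 2,2,2-trifluoroethyl prop-2-enoate | C=CC(=O)OCC(F)(F)F | starting material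
17 | hydroxy ester: 2,2,2-trifluoroethyl 3-[C10-(hydroxymethyl) ring A]propanoate, C9 trans to C6 (not isolated) | CC(C)(C)[Si](C)(C)OC[C@H]1[C@](CO)(CCC(=O)OCC(F)(F)F)CC=CC1(C)C | intermediate
18 | 7-[(tert-butyldimethylsilyloxy)methyl]-8,8-dimethyl-2-oxaspiro[5.5]undec-9-en-3-one (C9 trans to C6) | CC1(C)C=CC[C@]2(COC(=O)CC2)[C@@H]1CO[Si](C)(C)C(C)(C)C | intermediate
19 | allylic alcohol: 11-hydroxy derivative of 18 (C1 hydroxyl cis to C9; not isolated in the main route) | CC1(C)C=C[C@@H](O)[C@]2(COC(=O)CC2)[C@@H]1CO[Si](C)(C)C(C)(C)C | intermediate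
20 | 7-[(tert-butyldimethylsilyloxy)methyl]-8,8-dimethyl-2-oxaspiro[5.5]undec-9-ene-3,11-dione | CC1(C)C=CC(=O)[C@]2(COC(=O)CC2)[C@@H]1CO[Si](C)(C)C(C)(C)C | intermediate
21 | N-methoxy-N-methylpropanamide | CCC(=O)N(C)OC | starting material
22 | 4-propanoyl derivative of 20 (keto form drawn; C8 labile) | CC1(C)C=CC(=O)[C@]2(COC(=O)C(C(=O)CC)C2)[C@@H]1CO[Si](C)(C)C(C)(C)C | intermediate
23 | selenide: 4-(phenylselanyl)-4-propanoyl derivative of 20 (C8 epimers; not isolated) | CC1(C)C=CC(=O)[C@]2(COC(=O)C(C(=O)CC)([Se]c3ccccc3)C2)[C@@H]1CO[Si](C)(C)C(C)(C)C | intermediate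
24 | 7-[(tert-butyldimethylsilyloxy)methyl]-8,8-dimethyl-4-propanoyl-2-oxaspiro[5.5]undeca-4,9-diene-3,11-dione | CC1(C)C=CC(=O)[C@]2(COC(=O)C(C(=O)CC)=C2)[C@@H]1CO[Si](C)(C)C(C)(C)C | intermediate
25 | buta-1,3-diene | C=CC=C | starting material
26 | Diels–Alder adduct (ring C cyclohexene with C12=C13 cis-fused to the lactone at C8–C9; C8 propanoyl; C11 syn to C1) | CC1(C)C=CC(=O)[C@]2(COC(=O)[C@@]3(C(=O)CC)CC=CC[C@H]32)[C@@H]1CO[Si](C)(C)C(C)(C)C | intermediate
27 | 2-bromopropanoyl analogue of 26 (C16 epimers) | CC1(C)C=CC(=O)[C@]2(COC(=O)[C@@]3(C(=O)C(C)Br)CC=CC[C@H]32)[C@@H]1CO[Si](C)(C)C(C)(C)C | intermediate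
28 | 6-O-silyl 16-deoxy precursor (bicyclo[3.2.1]octan-15-one with 16-methyl exo) | CC1(C)C=CC(=O)[C@]2(COC(=O)[C@@]34C[C@@H](CC[C@H]32)[C@H](C)C4=O)[C@@H]1CO[Si](C)(C)C(C)(C)C | intermediate
29 | 6-O-tert-butyldimethylsilyl ether of 30 | CC1(C)C=CC(=O)[C@]2(COC(=O)[C@@]34C[C@@H](CC[C@H]32)[C@](C)(O)C4=O)[C@@H]1CO[Si](C)(C)C(C)(C)C | intermediate
30 | target CNP0530135.1 (6,16-dihydroxy-1,15-dioxo-6,7-seco-ent-kaur-2-en-7,20-olide) | CC1(C)C=CC(=O)[C@]2(COC(=O)[C@@]34C[C@@H](CC[C@H]32)[C@](C)(O)C4=O)[C@@H]1CO | target

**Step count and risks**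

Total step count: 17. Longest linear sequence: 17 steps (from 1).

Steps most likely to fail:

1. Step 15. The C16 radical may close on C12 (six-membered closure to a bicyclo[2.2.2]octane) or be reduced before it cyclises. The fallback sets out from 26 and replaces the radical by an organopalladium closure. Soft enolisation (t-BuMe2SiOTf, Et3N, CH2Cl2) should give the (Z)-silyl enol ether F1. Stoichiometric Pd(OAc)2 in MeCN then forms a divalent palladium enolate at C16 that carbopalladates the ring C alkene at C13; β-hydride elimination should give the bicyclo[3.2.1]octenone F2 with a C11=C12 double bond. Diimide (potassium azodicarboxylate, AcOH, MeOH) should saturate only this strained, unconjugated alkene, and the route is rejoined at 28.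

2. Step 10. The ene step must deliver selenium to C3, which is flanked by the quaternary C4, so slow conversion or degradation on prolonged heating may result. The fallback sets out from 13, where C1 is doubly allylic and the unhindered exocyclic methylene is the ene partner. Catalytic SeO2 with t-BuOOH (CH2Cl2, rt) should give the bis-allylic diol F3. VO(acac)2/t-BuOOH should then epoxidise the exocyclic alkene, to which both hydroxyls direct, giving epoxy diol F4. Selective silylation of the primary hydroxyl (t-BuMe2SiCl, imidazole, −20 °C) gives F5. The Cp2TiCl2/Zn coupling with 16 then gives 19 as an isolated compound, and Dess–Martin periodinane returns to the route at 20.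

3. Step 2. Metalation may take place at the allylic methylene next to the silyloxyethyl chain, with loss of silanolate, and the enantioselectivity of a 2-substituted allylborane toward an enal may fall short. The fallback sets out from 1 and 3 and moves stereocontrol to a ketone reduction. The dianion of 1 (n-BuLi, TMEDA, Et2O) adds to 3 to give the racemic diol F6. MnO2 (CH2Cl2) should oxidise only the allylic secondary alcohol, to hydroxy dienone F7. Corey–Bakshi–Shibata reduction with (S)-1-methyl-3,3-diphenyl-tetrahydro-1H,3H-pyrrolo[1,2-c][1,3,2]oxazaborole (cat.) and BH3·SMe2 should set the (R)-carbinol, and the route is rejoined at 7.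

Further compounds
F1 | step 15 | (Z)-tert-butyldimethylsilyl enol ether of 26 (C15 silyloxy; C15=C16) | CC1(C)C=CC(=O)[C@]2(COC(=O)[C@@]3(/C(O[Si](C)(C)C(C)(C)C)=C/C)CC=CC[C@H]32)[C@@H]1CO[Si](C)(C)C(C)(C)C
F2 | step 15 | 11,12-didehydro analogue of 28 (bicyclo[3.2.1]oct-ene) | CC1(C)C=CC(=O)[C@]2(COC(=O)[C@@]34C[C@@H](C=C[C@H]32)[C@H](C)C4=O)[C@@H]1CO[Si](C)(C)C(C)(C)C
F3 | step 10 | 2-(hydroxymethyl)-3,3-dimethyl-6-methylidenecyclohex-4-en-1-ol (C1 hydroxyl trans to the hydroxymethyl group; C5 as in 13) | CC1(C)C=C[C@@H](O)C(=C)[C@@H]1CO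
F4 | step 10 | spiro-epoxy diol from F3 (epoxide oxygen cis to the C1 hydroxyl) | CC1(C)C=C[C@@H](O)[C@]2(CO2)[C@@H]1CO
F5 | step 10 | primary tert-butyldimethylsilyl ether of F4 | CC1(C)C=C[C@@H](O)[C@]2(CO2)[C@@H]1CO[Si](C)(C)C(C)(C)C
F6 | step 2 | racemic 7-methyl-3-methylideneoct-6-ene-1,5-diol | CC(C)=CC(O)CC(=C)CCO
F7 | step 2 | 8-hydroxy-2-methyl-6-methylideneoct-2-en-4-one | CC(C)=CC(=O)CC(=C)CCO
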